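## Structural features

Cathafuran C is an achiral 2-arylbenzofuran. Ring A is the benzo ring of a 1-benzofuran with a free hydroxyl at C6, and C2 of the furan is bonded to C1' of a separate benzene, ring B. Ring B is pentasubstituted: C1' carries the benzofuran, C2' and C3' are fused to a 2,2-dimethyl-2H-pyran (C2'–CH=CH–C(CH3)2–O–C3'), C4' is the only C–H, C5' carries a free phenol and C6' a 3-methylbut-2-enyl (prenyl) group. There is no stereocentre, so no stereocentres stand next to each other; the problem is regiochemistry and congestion. Three carbon substituents sit side by side (C6' prenyl, C1' benzofuranyl, C2' vinyl), both flanking groups lie ortho to the biaryl bond, and the electronically most activated carbon, C4' between the two oxygens, must stay unsubstituted. The fragile elements are the chromene and prenyl olefins, the ortho-prenylphenol (acid closes it to a chroman) and the electron-rich phenols and benzofuran. The end game therefore has to avoid acid, oxidants and catalytic hydrogenation. The key step exploits the fact that C6' is ortho to the oxygen on C5' and C2' is ortho to the oxygen on C3', so each carbon substituent can be delivered from its neighbouring oxygen by a [3,3] shift while C4' is held by a removable bromine. Ring B is a 5-substituted resorcinol whose two oxygens are equivalent until they are alkylated, so a symmetric 4-bromo-3,5-dihydroxybenzoate can serve as its source.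

## Logic of the disconnections

**19 ⇒ 18 ⇒ 17.** The O–H bond on ring A is traced back to an O–Si bond and the C4'–H bond to a C4'–Br bond. The silyl ether keeps the ring A phenol inert through alkylation and heating, and the bromine is the blocking atom the key step needs. Nothing in the skeleton changes, so 17 already holds every carbon of 19. The forward steps must remove bromine without touching two olefins (no H2 over metal) and remove silicon without acid.

**17 ⇒ 14 (key disconnection).** The C6'–CH2 bond of the prenyl group and the C2'–CH bond of the pyran are cut, and both five-carbon units are moved back onto the oxygens of C5' and C3' as a 1,1-dimethylallyl and a 1,1-dimethylpropargyl ether. This removes the pyran ring and both hindered C–C bonds at once and leaves a flat 2-arylbenzofuran bis-ether. The forward step must run two [3,3] shifts in one pot, each to the ortho carbon next to the benzofuran and not to C4', and the tertiary allyl ether must rearrange before it fragments.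

**14 ⇒ 13 + 11; 13 ⇒ 12; 12 ⇒ 10 + 11.** The two tertiary C–O ether bonds are cut. Both units come from the same chloride 11, and the allyl ether is an alkyne reduced by one H2 before the second alkyne is introduced, so that alkyne never meets hydrogen. This reaches the symmetric diol 10. The demands are mono-alkylation of two equivalent phenols and a semihydrogenation that spares the C–Br bond.

**10 ⇒ 9 ⇒ 7 + 4 (through 8).** The furan is opened at the C2=C3 double bond and the O1–C2 bond, the retron of an intramolecular ester Wittig reaction. The two ring B phenols are masked as acetals during acylation. The molecule falls into two benzene pieces of similar size, a symmetric acid and a phosphonium salt. The forward step needs exactly one free phenol in 4, and the acetals must later come off with the silyl ether intact.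

**7 ⇒ 6 ⇒ 5 and 4 ⇒ 3 ⇒ 2 ⇒ 1.** Only C–O and C–P bonds at functional groups are cut (acetal, ester, silyl ether, benzylic phosphonium), which leads to the commercial compounds 5 and 1. The one demand is selective silylation of the 4-hydroxyl of 1.

## Other disconnections considered

**Alternative 1:** The cut is the C1'–C2' bond of ring B, so that all six ring carbons come from an open polyketide-type chain.
- **Forward key step.** Thermolysis of the diketo-dioxinone A2 with methanolysis would release an acylketene and trap it as the methyl triketo ester A3. Cs2CO3 would then drive an aldol condensation of the ester α-carbon onto the benzofuranyl ketone, and dehydration and enolisation would give the resorcylate A1.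
- **In favour.** Ring B is built de novo, so the positions of benzofuran, prenyl, both oxygens and the lone hydrogen follow from chain connectivity alone. No blocking atom and no desymmetrisation of equivalent phenols is needed; on regiocontrol this plan is the better one. The ester at C2' also tells the two phenols apart.
- **Against.** A1 still lacks the pyran: the ester must be reduced, extended by three carbons and cyclised with both phenols handled on the way, four or more steps after the key step against two after 17. The prenyl-bearing carbon of A2 lies between two ketones and is open to retro-Claisen cleavage and to O-cyclisation to a pyranone. The aldol acceptor is a ketone deactivated by the electron-rich benzofuran and flanked by a branched carbon. The final acetal removal needs acid beside an ortho-prenylphenol and a chromene, whereas 18 is unmasked with fluoride.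
- **Comparison.** On structure, alternative 1 is stronger for the substitution pattern of ring B and weaker for the pyran. On mechanism, an ionic cascade with several competing enolate pathways stands against two pericyclic shifts whose only variable is ortho regiochemistry. Neither plan has a stereocentre to control, so they are equal there. On step economy the chosen plan is ahead, because step 11 delivers the prenyl group and the pyran together.

**Alternative 2:** The cut is the furan ring at C3–C3a and O1–C7a, giving the chromenyl methyl ketone A5 (all of ring B) and the dihaloarene A6 (ring A).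
- **Forward key step.** With Pd2(dba)3, a bisphosphine and NaOtBu the enolate of A5 would be arylated at the C–I bond of A6, and the enolate oxygen of the new aryl ketone would then displace the neighbouring bromide on palladium to close the furan and give A4.
- **In favour.** The plan is convergent: a finished ring B piece meets a very simple ring A piece, and the C2–C1' bond is already present as the ketone C–C bond. Only one step (acetal removal) follows the key step. On convergence and on the length of the ring A branch this plan is the better one, and it avoids the statistical mono-alkylation of 10.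
- **Against.** It does not address the real difficulty. A5 is a pentasubstituted benzene in which the acetyl group is flanked by the prenyl group and the chromene, so the same two hindered ortho C–C bonds must still be made beforehand, most plausibly by the chemistry of step 11. The C–O reductive elimination that closes the furan is the harder half of the tandem, and a second C-arylation of the mono-arylated ketone competes with it. The final double acetal cleavage needs acid on the complete, acid-sensitive skeleton.
- **Comparison.** On structure, alternative 2 solves ring A and the furan elegantly and leaves ring B unsolved. On mechanism, it depends on ligand-controlled catalysis at a ketone with two ortho substituents, against a thermal isomerisation that needs no reagent. On step economy after the key step it is the equal or slightly the better, but over the whole route it is longer because of A5.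

**Alternative 3:** The cuts are the C1'–C2' and C3'–C4' bonds of ring B, giving the α-prenyl benzofuranyl enone A8 and dimethyl malonate A9.
- **Forward key step.** Under NaOMe, A9 would add to the β-carbon of A8 (Michael addition), and the methyl ketone enolate would then close onto one malonate ester (Claisen/Dieckmann-type condensation) to give the cyclohexane-1,3-dione A7.
- **In favour.** The reagents are cheap and the reaction is a classical, scalable entry to 5-substituted resorcinols. As in alternative 1 the ring B pattern follows from connectivity, so on regiocontrol without a blocking atom it is the equal or the better of the chosen plan.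
- **Against.** A7 is at the wrong oxidation level, and dehydrogenation to the resorcinol calls for halogen or quinone oxidants that also attack the prenyl olefin and the benzofuran. Its three stereocentres are made only to be erased. Conjugate addition to an α-branched, β-heteroaryl enone is slow and reversible. The ester at C2' must still be turned into the pyran and the two phenols told apart. Making A8 itself has a regiochemical problem, namely on which side of an unsymmetrical ketone the aldol condensation takes place.
- **Comparison.** On structure, ring B is reached only as a saturated precursor with neither the aromatic ring nor the pyran in place. On mechanism, robust ionic steps are followed by a chemoselectivity problem in the oxidation that the pericyclic plan does not have. On step economy it is clearly longer after the key step (aromatisation, ester conversion, annulation, deprotection).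

Key step: step 11

Remark: primed locants C1'–C6' denote ring B, with C1' bonded to C2 of the benzofuran. The bis-ether 14 and the chromenol 17 are isomers (C33H43BrO4Si) whose names and structures agree, so neither needed correction. No compound of the route has a stereocentre; the only stereo-element is the olefin geometry of the transient 16.

## Route

Step 1
Reactants: 1 2,4-dihydroxybenzaldehyde
Product: 2 2-hydroxy-4-(triisopropylsilyloxy)benzaldehyde
Conditions: TIPSCl (1.05 equiv), imidazole, CH2Cl2, 0 °C to rt
Reagents that add atoms: chlorotriisopropylsilane, CC(C)[Si](Cl)(C(C)C)C(C)C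
Why: The 2-hydroxyl is held in a hydrogen bond to the formyl group and is flanked by it, so the bulky silyl chloride should react at the freer and more nucleophilic 4-hydroxyl (regioselective phenol silylation).

Step 2
Reactants: 2 2-hydroxy-4-(triisopropylsilyloxy)benzaldehyde
Product: 3 2-(hydroxymethyl)-5-(triisopropylsilyloxy)phenol
Conditions: NaBH4, THF/MeOH, 0 °C
Reagents that add atoms: none
Why: Borohydride reduction of the aryl aldehyde to the benzylic alcohol; the aryl silyl ether and the phenol are inert at 0 °C, and the product is used without storage.

Step 3
Reactants: 3 2-(hydroxymethyl)-5-(triisopropylsilyloxy)phenol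
Product: 4 {[2-hydroxy-4-(triisopropylsilyloxy)phenyl]methyl}triphenylphosphonium bromide
Conditions: PPh3·HBr (1.0 equiv), MeCN, 70 °C
Reagents that add atoms: triphenylphosphine hydrobromide, [Br-].c1ccc(cc1)[PH+](c1ccccc1)c1ccccc1
Why: The benzylic alcohol, activated by the ortho-hydroxyl and the para-silyloxy group, ionises under the mild acid and is captured by PPh3 (SN1-type phosphonium salt formation, the standard entry to 2-hydroxybenzylphosphonium salts). The aryl TIPS ether should tolerate this weakly acidic, water-poor medium.

Step 4
Reactants: 5 methyl 4-bromo-3,5-dihydroxybenzoate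
Product: 6 methyl 4-bromo-3,5-bis(methoxymethoxy)benzoate
Conditions: MOMCl (2.5 equiv), iPr2NEt, CH2Cl2, 0 °C to rt
Reagents that add atoms: chloromethyl methyl ether, COCCl
Why: Double O-alkylation of the two equivalent, fairly acidic ortho-bromophenols (acetal formation). The MOM ethers survive the basic and thermal steps ahead and are removable with acid that spares an aryl silyl ether.

Step 5
Reactants: 6 methyl 4-bromo-3,5-bis(methoxymethoxy)benzoate
Product: 7 4-bromo-3,5-bis(methoxymethoxy)benzoic acid
Conditions: LiOH·H2O, THF/MeOH/H2O, rt; then 1 M HCl to pH 4, 0 °C
Reagents that add atoms: lithium hydroxide, [Li+].[OH-]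
Why: Saponification of a methyl ester with no ortho substituents next to the carboxyl; cold acidification only to pH 4 keeps the acetals.

Step 6
Reactants: 7 4-bromo-3,5-bis(methoxymethoxy)benzoic acid; 4 {[2-hydroxy-4-(triisopropylsilyloxy)phenyl]methyl}triphenylphosphonium bromide
Product: 9 2-[4-bromo-3,5-bis(methoxymethoxy)phenyl]-6-(triisopropylsilyloxy)-1-benzofuran, via O-aroyl phosphonium salt 8 (not isolated)
Conditions: DCC, DMAP (cat.), CH2Cl2, rt; filter, evaporate; then Et3N, toluene, 110 °C
Reagents that add atoms: none
Why: Steglich esterification acylates the only free phenol of 4; Et3N then forms the benzylic ylide, which attacks the neighbouring ester carbonyl in a five-membered intramolecular Wittig olefination that creates C2=C3 of the furan and expels Ph3PO. Neutral activation of the acid (no acid chloride, no HCl) protects the acetals.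

Step 7
Reactants: 9 2-[4-bromo-3,5-bis(methoxymethoxy)phenyl]-6-(triisopropylsilyloxy)-1-benzofuran
Product: 10 2-bromo-5-[6-(triisopropylsilyloxy)-1-benzofuran-2-yl]benzene-1,3-diol
Conditions: HCl (2 M in MeOH), THF, 40 °C
Reagents that add atoms: none
Why: Acid-catalysed transacetalisation of the aryl MOM ethers to the solvent; aryl silyl ethers are far more stable to acid than to base, and the aryl bromide and the benzofuran are inert.

Step 8
Reactants: 10 2-bromo-5-[6-(triisopropylsilyloxy)-1-benzofuran-2-yl]benzene-1,3-diol; 11 3-chloro-3-methylbut-1-yne
Product: 12 2-bromo-3-(2-methylbut-3-yn-2-yloxy)-5-[6-(triisopropylsilyloxy)-1-benzofuran-2-yl]phenol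
Conditions: 11 (0.9 equiv, slow addition), DBU (1.0 equiv), CuCl2·2H2O (1 mol %), dry MeCN, 0 °C
Reagents that add atoms: none
Why: Copper-catalysed O-propargylation of phenols with tertiary propargylic chlorides proceeds through a copper acetylide-derived electrophile and accepts ortho-substituted phenols at 0 °C. A slight deficit of 11 should favour the mono-ether, with unreacted 10 recovered and recycled.

Step 9
Reactants: 12 2-bromo-3-(2-methylbut-3-yn-2-yloxy)-5-[6-(triisopropylsilyloxy)-1-benzofuran-2-yl]phenol
Product: 13 2-bromo-3-(2-methylbut-3-en-2-yloxy)-5-[6-(triisopropylsilyloxy)-1-benzofuran-2-yl]phenol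
Conditions: H2 (1 atm), Pd/CaCO3 poisoned with Pb(OAc)2, quinoline, EtOAc, rt
Reagents that add atoms: none
Why: Lindlar-type semihydrogenation of the terminal alkyne stops at the alkene on the lead- and quinoline-poisoned surface; the aryl bromide, the benzofuran and the silyl ether should not react on this catalyst.

Step 10
Reactants: 13 2-bromo-3-(2-methylbut-3-en-2-yloxy)-5-[6-(triisopropylsilyloxy)-1-benzofuran-2-yl]phenol; 11 3-chloro-3-methylbut-1-yne
Product: 14 2-[4-bromo-3-(2-methylbut-3-yn-2-yloxy)-5-(2-methylbut-3-en-2-yloxy)phenyl]-6-(triisopropylsilyloxy)-1-benzofuran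
Conditions: 11 (3 equiv), DBU, CuCl2·2H2O (1 mol %), dry MeCN, 0 °C; work-up and chromatography below 30 °C
Reagents that add atoms: none
Why: The same copper-catalysed propargylation on the remaining phenol; at 0 °C the tertiary allyl aryl ether should neither ionise nor rearrange, and the alkyne arrives only after the hydrogenation.

Step 11
Reactants: 14 2-[4-bromo-3-(2-methylbut-3-yn-2-yloxy)-5-(2-methylbut-3-en-2-yloxy)phenyl]-6-(triisopropylsilyloxy)-1-benzofuran
Product: 17 8-bromo-2,2-dimethyl-6-(3-methylbut-2-enyl)-5-[6-(triisopropylsilyloxy)-1-benzofuran-2-yl]-2H-chromen-7-ol, via ortho-prenylphenol propargyl ether 15 (not isolated), via dienyl ortho-quinone methide 16 (not isolated)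
Conditions: degassed PhNEt2, Ar, 110 °C, then 180 °C
Reagents that add atoms: none
Why: These are two consecutive aromatic Claisen rearrangements, each a known reaction class of aryl 1,1-dimethylallyl ethers and aryl 1,1-dimethylpropargyl ethers. Near 110 °C the allyl ether on the oxygen of C5' should rearrange through a chair [3,3] transition state to C6', and the dienone tautomerises to the ortho-prenylphenol 15. At 180 °C the propargyl ether on the oxygen of C3' shifts to C2' to give an ortho-allenyl dienone, which enolises and passes by a 1,5-hydrogen shift into the (Z)-dienyl ortho-quinone methide 16. The pyran closes by a thermally allowed disrotatory oxa-6π electrocyclisation of 16, which forms the O–C(CH3)2 bond and restores the aromatic ring. No stereocentre is created. The selectivity needed is attack at C6' and C2' and not at C4'; the bromine on C4' secures it, because a shift onto that carbon gives a dienone with no hydrogen to lose that can only revert, and the para carbon C1' is blocked by the benzofuran. The gap in activation temperature between the two ethers fixes the order of events. The amine solvent buffers the new phenol so that the prenyl group does not cyclise onto it.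

Step 12
Reactants: 17 8-bromo-2,2-dimethyl-6-(3-methylbut-2-enyl)-5-[6-(triisopropylsilyloxy)-1-benzofuran-2-yl]-2H-chromen-7-ol
Product: 18 2,2-dimethyl-6-(3-methylbut-2-enyl)-5-[6-(triisopropylsilyloxy)-1-benzofuran-2-yl]-2H-chromen-7-ol
Conditions: Pd(OAc)2 (10 mol %), PPh3 (40 mol %), HCO2Na (5 equiv), degassed DMF, 100 °C
Reagents that add atoms: none
Why: Zerovalent palladium formed in situ inserts into the C4'–Br bond, formate exchanges onto the metal and loses CO2, and reductive elimination of the aryl palladium hydride gives the C4'–H bond (palladium-catalysed transfer hydrodehalogenation). No H2 and no metal surface are present, so the prenyl and chromene olefins should survive; any loss of the silyl group here is harmless because the next step removes it.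

Step 13
Reactants: 18 2,2-dimethyl-6-(3-methylbut-2-enyl)-5-[6-(triisopropylsilyloxy)-1-benzofuran-2-yl]-2H-chromen-7-ol
Product: 19 cathafuran C, 5-(6-hydroxy-1-benzofuran-2-yl)-2,2-dimethyl-6-(3-methylbut-2-enyl)-2H-chromen-7-ol
Conditions: TBAF (1.2 equiv), AcOH (1.2 equiv), THF, 0 °C
Reagents that add atoms: none
Why: Fluoride cleaves the aryl O–Si bond, driven by the Si–F bond strength; the acetic acid buffer keeps the electron-rich bis-phenol protonated against air oxidation and is too weak to cyclise the prenyl group onto the phenol or to open the chromene.

## Compound list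

1 | 2,4-dihydroxybenzaldehyde | O=Cc1ccc(O)cc1O | starting material
2 | 2-hydroxy-4-(triisopropylsilyloxy)benzaldehyde | O=Cc1ccc(O[Si](C(C)C)(C(C)C)C(C)C)cc1O | intermediate
3 | 2-(hydroxymethyl)-5-(triisopropylsilyloxy)phenol | OCc1ccc(O[Si](C(C)C)(C(C)C)C(C)C)cc1O | intermediate
4 | {[2-hydroxy-4-(triisopropylsilyloxy)phenyl]methyl}triphenylphosphonium bromide | [Br-].Oc1cc(O[Si](C(C)C)(C(C)C)C(C)C)ccc1C[P+](c1ccccc1)(c1ccccc1)c1ccccc1 | intermediate
5 | methyl 4-bromo-3,5-dihydroxybenzoate | COC(=O)c1cc(O)c(Br)c(O)c1 | starting material
6 | methyl 4-bromo-3,5-bis(methoxymethoxy)benzoate | COCOc1cc(cc(OCOC)c1Br)C(=O)OC | intermediate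
7 | 4-bromo-3,5-bis(methoxymethoxy)benzoic acid | COCOc1cc(cc(OCOC)c1Br)C(=O)O | intermediate
8 | {[2-(4-bromo-3,5-bis(methoxymethoxy)benzoyloxy)-4-(triisopropylsilyloxy)phenyl]methyl}triphenylphosphonium bromide | [Br-].COCOc1cc(cc(OCOC)c1Br)C(=O)Oc1cc(O[Si](C(C)C)(C(C)C)C(C)C)ccc1C[P+](c1ccccc1)(c1ccccc1)c1ccccc1 | intermediate
9 | 2-[4-bromo-3,5-bis(methoxymethoxy)phenyl]-6-(triisopropylsilyloxy)-1-benzofuran | COCOc1cc(cc(OCOC)c1Br)-c1cc2ccc(O[Si](C(C)C)(C(C)C)C(C)C)cc2o1 | intermediate
10 | 2-bromo-5-[6-(triisopropylsilyloxy)-1-benzofuran-2-yl]benzene-1,3-diol | Oc1cc(cc(O)c1Br)-c1cc2ccc(O[Si](C(C)C)(C(C)C)C(C)C)cc2o1 | intermediate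
11 | 3-chloro-3-methylbut-1-yne | CC(C)(Cl)C#C | starting material
12 | 2-bromo-3-(2-methylbut-3-yn-2-yloxy)-5-[6-(triisopropylsilyloxy)-1-benzofuran-2-yl]phenol | C#CC(C)(C)Oc1cc(cc(O)c1Br)-c1cc2ccc(O[Si](C(C)C)(C(C)C)C(C)C)cc2o1 | intermediate
13 | 2-bromo-3-(2-methylbut-3-en-2-yloxy)-5-[6-(triisopropylsilyloxy)-1-benzofuran-2-yl]phenol | C=CC(C)(C)Oc1cc(cc(O)c1Br)-c1cc2ccc(O[Si](C(C)C)(C(C)C)C(C)C)cc2o1 | intermediate
14 | 2-[4-bromo-3-(2-methylbut-3-yn-2-yloxy)-5-(2-methylbut-3-en-2-yloxy)phenyl]-6-(triisopropylsilyloxy)-1-benzofuran | C#CC(C)(C)Oc1cc(cc(OC(C)(C)C=C)c1Br)-c1cc2ccc(O[Si](C(C)C)(C(C)C)C(C)C)cc2o1 | intermediate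
15 | 2-bromo-3-(2-methylbut-3-yn-2-yloxy)-6-(3-methylbut-2-enyl)-5-[6-(triisopropylsilyloxy)-1-benzofuran-2-yl]phenol | C#CC(C)(C)Oc1cc(-c2cc3ccc(O[Si](C(C)C)(C(C)C)C(C)C)cc3o2)c(CC=C(C)C)c(O)c1Br | intermediate
16 | (6Z)-2-bromo-3-hydroxy-6-(3-methylbut-2-enylidene)-4-(3-methylbut-2-enyl)-5-[6-(triisopropylsilyloxy)-1-benzofuran-2-yl]cyclohexa-2,4-dien-1-one | O=C1C(Br)=C(O)C(CC=C(C)C)=C(-c2cc3ccc(O[Si](C(C)C)(C(C)C)C(C)C)cc3o2)/C1=C/C=C(C)C | intermediate
17 | 8-bromo-2,2-dimethyl-6-(3-methylbut-2-enyl)-5-[6-(triisopropylsilyloxy)-1-benzofuran-2-yl]-2H-chromen-7-ol | CC(C)=CCc1c(O)c(Br)c2OC(C)(C)C=Cc2c1-c1cc2ccc(O[Si](C(C)C)(C(C)C)C(C)C)cc2o1 | intermediate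
18 | 2,2-dimethyl-6-(3-methylbut-2-enyl)-5-[6-(triisopropylsilyloxy)-1-benzofuran-2-yl]-2H-chromen-7-ol | CC(C)=CCc1c(O)cc2OC(C)(C)C=Cc2c1-c1cc2ccc(O[Si](C(C)C)(C(C)C)C(C)C)cc2o1 | intermediate
19 | cathafuran C, 5-(6-hydroxy-1-benzofuran-2-yl)-2,2-dimethyl-6-(3-methylbut-2-enyl)-2H-chromen-7-ol | CC(C)=CCc1c(O)cc2c(c1-c1cc3ccc(O)cc3o1)C=CC(C)(C)O2 | target

## Step count and least certain steps

Total: 13 steps. Longest linear sequence: 11 steps (1 to 19 through steps 1–3 and 6–13); the ring B branch from 5 is 10 steps.

**Step 11 (key step).**
- **Risk.** The most likely failure is thermal fragmentation of the tertiary allyl aryl ether (loss of the C5 unit as a diene, returning the phenol) before the [3,3] shift to the crowded C6' takes place. A second risk is a shift onto the brominated C4' followed by irreversible loss of bromine instead of reversal, which would open that position to alkylation. Both arise because the wanted ortho carbons lie next to the bulky benzofuran and the pot must reach 180 °C for the propargyl arm.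
- **Fallback.** The two shifts are separated and their order inverted, setting out from 12.
  - Heating 12 alone in PhNEt2 at 180 °C should give 8-bromo-2,2-dimethyl-5-[6-(triisopropylsilyloxy)-1-benzofuran-2-yl]-2H-chromen-7-ol F1.
  - Copper-catalysed propargylation of F1 with 11 would give 8-bromo-2,2-dimethyl-7-(2-methylbut-3-yn-2-yloxy)-5-[6-(triisopropylsilyloxy)-1-benzofuran-2-yl]-2H-chromene F2.
  - Semihydrogenation over Pd/CaCO3 poisoned with Pb(OAc)2 would give 8-bromo-2,2-dimethyl-7-(2-methylbut-3-en-2-yloxy)-5-[6-(triisopropylsilyloxy)-1-benzofuran-2-yl]-2H-chromene F3.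
  - The allyl shift is then run under Eu(fod)3 catalysis in CHCl3 at 50 °C, where the Lewis-acid-accelerated [3,3] shift should outrun fragmentation. The fallback returns to the route at 17.

**Step 12.**
- **Risk.** Oxidative addition may be slow at a C–Br bond that is electron-rich and flanked by two oxygens, so the catalyst may decompose first. Palladium hydride may also migrate the prenyl double bond.
- **Fallback.** This sets out from 17 and uses a radical chain reduction in place of palladium catalysis: Bu3SnH with AIBN in toluene at 85 °C. The aryl radical at C4' has no olefin within cyclisation range and is expected to be quenched to the C–H bond. The fallback returns at 18 and passes through no new compound (F0).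

**Step 8.**
- **Risk.** Over-alkylation to the bis-ether together with incomplete conversion is likely, because the two phenols of 10 are equivalent and too far apart to influence each other, so the product distribution tends towards the statistical one.
- **Fallback.** This sets out from 10 and moves the desymmetrisation from the alkylation to the reduction. Exhaustive propargylation with excess 11 under the same copper catalysis would give 2-[4-bromo-3,5-bis(2-methylbut-3-yn-2-yloxy)phenyl]-6-(triisopropylsilyloxy)-1-benzofuran F4. Semihydrogenation over Pd/CaCO3 poisoned with Pb(OAc)2 would be stopped after one equivalent of H2, and the alkyne/alkene mixture separated on silica impregnated with AgNO3, with recovered F4 recycled. The fallback returns at 14 and bypasses 12 and 13.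

**Step 3.**
- **Risk.** Self-condensation of the strongly activated benzylic alcohol (ring alkylation through the quinone methide) may compete with capture by the phosphine, and HBr may partly cleave the silyl ether.
- **Fallback.** This avoids the benzylic alcohol and the phosphonium salt altogether and sets out from 2 and 7. Steglich esterification (DCC, DMAP, CH2Cl2, 0 °C) would give [2-formyl-5-(triisopropylsilyloxy)phenyl] 4-bromo-3,5-bis(methoxymethoxy)benzoate F5. An intramolecular McMurry-type aldehyde–ester reductive coupling with low-valent titanium generated from TiCl3 and Zn in refluxing DME would then form the furan C2=C3 bond. The fallback returns at 9 and bypasses 3, 4 and 8. Any acetal lost to the Lewis-acidic titanium salts is of no consequence, because step 7 removes both acetals anyway.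

## Further compounds

F1 | step 11 | 8-bromo-2,2-dimethyl-5-[6-(triisopropylsilyloxy)-1-benzofuran-2-yl]-2H-chromen-7-ol | CC1(C)C=Cc2c(O1)c(Br)c(O)cc2-c1cc2ccc(O[Si](C(C)C)(C(C)C)C(C)C)cc2o1
F2 | step 11 | 8-bromo-2,2-dimethyl-7-(2-methylbut-3-yn-2-yloxy)-5-[6-(triisopropylsilyloxy)-1-benzofuran-2-yl]-2H-chromene | CC1(C)C=Cc2c(O1)c(Br)c(OC(C)(C)C#C)cc2-c1cc2ccc(O[Si](C(C)C)(C(C)C)C(C)C)cc2o1
F3 | step 11 | 8-bromo-2,2-dimethyl-7-(2-methylbut-3-en-2-yloxy)-5-[6-(triisopropylsilyloxy)-1-benzofuran-2-yl]-2H-chromene | CC1(C)C=Cc2c(O1)c(Br)c(OC(C)(C)C=C)cc2-c1cc2ccc(O[Si](C(C)C)(C(C)C)C(C)C)cc2o1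
F0 | step 12 | none | none
F4 | step 8 | 2-[4-bromo-3,5-bis(2-methylbut-3-yn-2-yloxy)phenyl]-6-(triisopropylsilyloxy)-1-benzofuran | C#CC(C)(C)Oc1cc(cc(OC(C)(C)C#C)c1Br)-c1cc2ccc(O[Si](C(C)C)(C(C)C)C(C)C)cc2o1
F5 | step 3 | [2-formyl-5-(triisopropylsilyloxy)phenyl] 4-bromo-3,5-bis(methoxymethoxy)benzoate | COCOc1cc(cc(OCOC)c1Br)C(=O)Oc1cc(O[Si](C(C)C)(C(C)C)C(C)C)ccc1C=O
A1 | alternative 1 | methyl 2,4-dihydroxy-6-[6-(methoxymethoxy)-1-benzofuran-2-yl]-5-(3-methylbut-2-enyl)benzoate | COC(=O)c1c(O)cc(O)c(CC=C(C)C)c1-c1cc2ccc(OCOC)cc2o1
A2 | alternative 1 | 6-{4-[6-(methoxymethoxy)-1-benzofuran-2-yl]-3-(3-methylbut-2-enyl)-2,4-dioxobutyl}-2,2-dimethyl-4H-1,3-dioxin-4-one | CC1(C)OC(=CC(=O)O1)CC(=O)C(CC=C(C)C)C(=O)c1cc2ccc(OCOC)cc2o1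
A3 | alternative 1 | methyl 7-[6-(methoxymethoxy)-1-benzofuran-2-yl]-6-(3-methylbut-2-enyl)-3,5,7-trioxoheptanoate | COC(=O)CC(=O)CC(=O)C(CC=C(C)C)C(=O)c1cc2ccc(OCOC)cc2o1
A4 | alternative 2 | 6-(methoxymethoxy)-2-[7-(methoxymethoxy)-2,2-dimethyl-6-(3-methylbut-2-enyl)-2H-chromen-5-yl]-1-benzofuran | CC(C)=CCc1c(OCOC)cc2OC(C)(C)C=Cc2c1-c1cc2ccc(OCOC)cc2o1
A5 | alternative 2 | 1-[7-(methoxymethoxy)-2,2-dimethyl-6-(3-methylbut-2-enyl)-2H-chromen-5-yl]ethan-1-one | CC(=O)c1c(CC=C(C)C)c(OCOC)cc2OC(C)(C)C=Cc12
A6 | alternative 2 | 2-bromo-1-iodo-4-(methoxymethoxy)benzene | COCOc1ccc(I)c(Br)c1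
A7 | alternative 3 | methyl 2-[6-(methoxymethoxy)-1-benzofuran-2-yl]-3-(3-methylbut-2-enyl)-4,6-dioxocyclohexane-1-carboxylate (racemic, all-trans isomer drawn) | COC(=O)[C@@H]1C(=O)CC(=O)[C@H](CC=C(C)C)[C@H]1c1cc2ccc(OCOC)cc2o1
A8 | alternative 3 | (3E)-3-{[6-(methoxymethoxy)-1-benzofuran-2-yl]methylidene}-6-methylhept-5-en-2-one | CC(=O)/C(CC=C(C)C)=C/c1cc2ccc(OCOC)cc2o1
A9 | alternative 3 | dimethyl malonate | COC(=O)CC(=O)OC
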